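**Remarks.** Atoms carry geranylgeraniol-type numbers: C1 = CH2OH of the hydroxyethylidene, C2=C3 the exocyclic alkene (C3 in the ring), C4 and C5 ring CH2, C6 the ring carbinol, C7 the ring carbon bearing methyl and side chain, C8–C10 chain CH2, C11 the methyl-bearing stereocentre, C12 the ketone, C13=C14 the enone alkene, C15 the tertiary carbinol, C20 the ring OCH2. TBS = tert-butyldimethylsilyl, TES = triethylsilyl. Compounds 1, 6, 12 and 21 are assumed to be purchasable.

## The problem

The target is a C20 chain in which one oxygen bridges C7 and C20, giving an oxepane (ring atoms O, C7, C6, C5, C4, C3, C20). C7 is a fully substituted ether carbon, C6 is a secondary carbinol whose hydroxyl is cis to the C7 methyl group, and C3 carries an exocyclic trisubstituted alkene whose C1 arm must lie on the C4 side, away from C20. Seven-membered ethers close reluctantly, and a closure at C7 must deliver oxygen to a hindered tertiary centre with defined configuration while six-membered closure at C6 stays available. C6 and C7 are adjacent and can control each other. C11 is separated from C7 by three methylene groups, cannot be relayed from the ring, and sits alpha to the C12 ketone where it epimerises under base. The C2=C3 geometry has to tell apart two ring methylene groups (C20H2 and C4H2) of nearly equal size. The gamma-hydroxy enone with its tertiary allylic alcohol (C12–C15) and the doubly allylic ether/alcohol array (C1–C3–C20) will not survive strong base, hydride or Lewis acid, so the enone must come last.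

The feature that opens the plan: with the ring oxygen deleted, C20, C3, C4, C5, C6 and C7 form a six-membered carbocycle in which C20 is bonded only to C7 and C3. A 3-hydroxy-2-methyl-2-alkylcyclohexanone with C20 as the carbonyl carbon is therefore the oxepane minus one oxygen. This hydroxy ketone, with OH cis to methyl, is what hydride reduction and enone cleavage of the Wieland–Miescher ketone provide, and the enone ring supplies C8–C10.

## Retrosynthesis

**C12–C13 and the end game (26 ⇒ 25 ⇒ 24 ⇒ 20 + 23).** The silyl ethers of 25 are removed last. The C12–C13 bond is cut by a vinylmetal addition to aldehyde 20 followed by oxidation of 24. A phosphonate olefination at C13=C14 or an acylation at C11–C12 would each put a basic step next to the C11 stereocentre; this cut does not, and it brings C13–C15 in as the four-carbon iodide 23. Aldehyde 20 lacks the enone and the tertiary alcohol and traces through alcohol 19 to the tris-silyl ether 18. The forward steps must be non-basic.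

**C20 oxidation level (18 ⇒ 17 ⇒ 15).** The ring CH2–O of 18 is traced to the carbonyl of alkylidene lactone 15. A carbonyl at C20 is worth two later steps because it acidifies C3 and lets conjugation decide the alkene geometry. The forward sequence (partial reduction, then ionic reduction of acetate 17) must deliver hydride to C20 only and keep the alkene geometry.

**C2=C3 (15 ⇒ 13 ⇒ 11 + 12).** The alkene is cut by aldol condensation between lactone 11 and aldehyde 12. An olefination of a ring ketone at C3 would have no element to distinguish C20 from C4. Here the E isomer, with C1 anti to the carbonyl, is the thermodynamic product. Lactone 11 is enolisable only at C3.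

**The ring oxygen (11 ⇒ 10).** The O–C7 bond of 11 is traced to the C20–C7 bond of cyclohexanone 10 (Baeyer–Villiger transform). Against cutting C7–O or C20–O as ether closures, this cut needs no seven-membered cyclisation and no substitution at a tertiary carbon, and it transfers the C7 configuration by retention. Ketone 10 is a plain carbocycle. The forward step requires migration of C7 rather than C3 and a substrate free of alkenes.

**C9–C10 (10 ⇒ 5 + 7).** The side chain is cut between C9 and C10. The carboxyl group that enone cleavage leaves on C9 is used up as a radical precursor (redox-active ester 5), and C10–C12 arrives with C11 already set in bromide 7, through zinc reagent 9. Cutting C10–C11 instead would require an enolate alkylation in the presence of the ring ketone. The coupling is placed before the oxygen insertion so that no free acid ever sits next to the tertiary lactone oxygen.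

**Ring A of the starting material (5 ⇒ 4 ⇒ 3 ⇒ 2 ⇒ 1).** Keto acid 4 is the product of oxidative cleavage of the enone in 3: the beta-carbon becomes C20, the carbonyl carbon becomes the carboxyl group, one carbon is lost. Alcohol 2 comes from 1 by hydride reduction, which sets C6 relative to the purchased C7 centre. All ring stereochemistry thus derives from one commercial stereocentre and one substrate-controlled reduction.

## Roads not taken

**Alternative 1:** The obvious cut is C7–O by 7-endo opening of epoxy alcohol A1 (C20–OH onto the 6,7-epoxide, inversion at C7) to give A2. The chosen plan is better for three reasons. A1 needs two trisubstituted alkenes of defined geometry, one with its two allylic oxygens told apart, and a reagent-controlled epoxidation of one alkene beside the other. The closure sets 7-endo attack at the tertiary carbon against 6-exo attack at C6, and acid strong enough to favour C7 also ionises allylic C–O bonds. C6 and C7 would both rest on the epoxidation reagent, whereas here they come from one purchased centre.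

**Alternative 2:** Cut C3–C4 by intramolecular B-alkyl Suzuki–Miyaura coupling. Alkynol A3 would be converted to iodoalkene A4 by hydroxyl-directed trans-hydroalumination and iodination, which fixes the geometry; hydroboration of the vinyl group and palladium-catalysed closure would give 18. The geometry control is attractive. However, A3 needs an ether at the hindered tertiary oxygen made by substitution, C6 and C7 need their own asymmetric steps, and a seven-membered ring must be closed by cross-coupling under dilution. The count is higher and the ring is no easier.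

**Alternative 3:** Insert oxygen on the other side of C7: Baeyer–Villiger oxidation of 2,6-dimethylcyclohexanone A5 to lactone A6 (C7–O–C12). This places C7 and C11 in a 1,3-relationship on a ring, so C11 could in principle be equilibrated against C7. The two C7 substituents differ too little in size for a useful bias, C6 would have to be set in an aldol that creates a quaternary centre, and after opening A6 the oxepane would still have to be closed at a tertiary alcohol. In the chosen plan the insertion makes the oxepane itself.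

Key step: step 7

## Route

Step 1
Reactants: 1 (R)-Wieland–Miescher ketone [(8aR)-8a-methyl-3,4,8,8a-tetrahydronaphthalene-1,6(2H,7H)-dione]
Product: 2 (4aR,5R)-5-hydroxy-4a-methyl-4,4a,5,6,7,8-hexahydronaphthalen-2(3H)-one
Conditions: NaBH4 (0.3 equiv), EtOH, −10 °C
Reagents that add atoms: none
Why: Chemoselective 1,2-reduction: the saturated ketone is more electrophilic than the enone carbonyl, and hydride enters anti to the angular methyl group, so the new hydroxyl (C6) is cis to that methyl (substrate control from the purchased centre).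

Step 2
Reactants: 2 (4aR,5R)-5-hydroxy-4a-methyl-4,4a,5,6,7,8-hexahydronaphthalen-2(3H)-one
Product: 3 (4aR,5R)-5-(TBS-oxy)-4a-methyl-4,4a,5,6,7,8-hexahydronaphthalen-2(3H)-one
Conditions: TBSCl, imidazole, DMF, 40 °C
Reagents that add atoms: tert-butyldimethylsilyl chloride, CC(C)(C)[Si](C)(C)Cl
Why: Standard silylation of a secondary alcohol; the silyl ether later blocks acyl transfer from O7 to O6 in the lactone and withstands oxidants, enolate and hydride.

Step 3
Reactants: 3 (4aR,5R)-5-(TBS-oxy)-4a-methyl-4,4a,5,6,7,8-hexahydronaphthalen-2(3H)-one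
Product: 4 3-[(1S,2R)-2-(TBS-oxy)-1-methyl-6-oxocyclohexyl]propanoic acid
Conditions: RuCl3·xH2O (cat.), NaIO4, MeCN/EtOAc/H2O, 0 °C → rt
Reagents that add atoms: sodium periodate, [Na+].[O-]I(=O)(=O)=O; water, O
Why: RuO4 formed in the flask cleaves the enone C=C (oxidative degradation of bicyclic enones to keto acids): the beta-carbon becomes the C20 ketone, the enone carbonyl carbon ends as the carboxyl group and the alpha-carbon is lost as CO2. No stereocentre is involved.

Step 4
Reactants: 4 3-[(1S,2R)-2-(TBS-oxy)-1-methyl-6-oxocyclohexyl]propanoic acid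
Product: 5 4,5,6,7-tetrachloro-1,3-dioxoisoindolin-2-yl 3-[(1S,2R)-2-(TBS-oxy)-1-methyl-6-oxocyclohexyl]propanoate
Conditions: N-hydroxytetrachlorophthalimide, N,N′-diisopropylcarbodiimide, DMAP (cat.), CH2Cl2, rt
Reagents that add atoms: N-hydroxytetrachlorophthalimide, ON1C(=O)c2c(Cl)c(Cl)c(Cl)c(Cl)c2C1=O
Why: Carbodiimide esterification gives the redox-active ester needed for single-electron decarboxylation.

Step 5
Reactants: 6 (S)-3-bromo-2-methylpropan-1-ol
Product: 7 [(2S)-3-bromo-2-methylpropoxy]triethylsilane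
Conditions: Et3SiCl, imidazole, CH2Cl2, 0 °C
Reagents that add atoms: triethylsilyl chloride, CC[Si](CC)(CC)Cl
Why: Silylation; the stereocentre (future C11) is not at a reacting atom, and a TES ether can later be removed beside TBS ethers.

Step 6
Reactants: 5 4,5,6,7-tetrachloro-1,3-dioxoisoindolin-2-yl 3-[(1S,2R)-2-(TBS-oxy)-1-methyl-6-oxocyclohexyl]propanoate; 7 [(2S)-3-bromo-2-methylpropoxy]triethylsilane
Product: 10 (2S,3R)-3-(TBS-oxy)-2-methyl-2-[(4R)-4-methyl-5-(TES-oxy)pentyl]cyclohexan-1-one, via Grignard reagent 8 (not isolated), via dialkylzinc 9 (not isolated)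
Conditions: 7, Mg, THF, 45 °C; ZnCl2 (0.5 equiv), THF, rt; then 5, NiCl2·glyme (20 mol %), 4,4′-di-tert-butyl-2,2′-bipyridine (40 mol %), THF/DMF, rt
Reagents that add atoms: magnesium, [Mg] (in 8 only); zinc chloride, [Zn+2].[Cl-].[Cl-] (zinc in 9 only)
Why: Nickel-catalysed decarboxylative alkyl–alkyl Negishi-type coupling of a redox-active ester with a dialkylzinc: the primary C9 radical formed on loss of CO2 is captured by an alkylnickel species and reductive elimination forms C9–C10. C11 is beta to the metal and is carried through unchanged; ketone and silyl ethers are inert to the organozinc.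

Step 7
Reactants: 10 (2S,3R)-3-(TBS-oxy)-2-methyl-2-[(4R)-4-methyl-5-(TES-oxy)pentyl]cyclohexan-1-one
Product: 11 (6R,7S)-6-(TBS-oxy)-7-methyl-7-[(4R)-4-methyl-5-(TES-oxy)pentyl]oxepan-2-one
Conditions: mCPBA, NaHCO3, CH2Cl2, 0 °C → rt
Reagents that add atoms: 3-chloroperbenzoic acid, OOC(=O)c1cccc(Cl)c1
Why: Baeyer–Villiger oxidation: the peracid adds to the C20 carbonyl to give a tetrahedral peroxy hemiketal, and the C20–C7 bond antiperiplanar to the O–O bond migrates to oxygen as 3-chlorobenzoate leaves. The closest known reaction type is the peracid oxidation of 2,2-disubstituted 3-acyloxy- or 3-silyloxycyclohexanones to 7,7-disubstituted ε-lactones. The oxepane ring is formed by one-atom ring expansion of the cyclohexanone (a 1,2-shift inside an existing ring), not by end-to-end closure, so neither medium-ring entropy nor a 6-exo/7-endo choice arises. No new stereocentre is created: C7 migrates with retention, so the configuration bought in 1 becomes that of the tertiary ether carbon, and C6 is untouched. The selectivity needed is migration of C7 rather than the C3 methylene; the fully substituted C7 stabilises the electron-deficient migration terminus far better than a primary carbon, even allowing for the inductive pull of the C6 silyloxy group. Chemoselectivity follows from the order of events: 10 has no alkene, and the bicarbonate buffer protects the silyl ethers and the new lactone.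

Step 8
Reactants: 11 (6R,7S)-6-(TBS-oxy)-7-methyl-7-[(4R)-4-methyl-5-(TES-oxy)pentyl]oxepan-2-one; 12 2-(TBS-oxy)acetaldehyde
Product: 13 (6R,7S)-6-(TBS-oxy)-3-[1-hydroxy-2-(TBS-oxy)ethyl]-7-methyl-7-[(4R)-4-methyl-5-(TES-oxy)pentyl]oxepan-2-one (diastereomer mixture at C3 and the carbinol carbon)
Conditions: LiN(i-Pr)2, THF, −78 °C; then 12, −78 °C; aq. NH4Cl
Reagents that add atoms: none
Why: Aldol addition of an ε-lactone lithium enolate; C3 is the only enolisable position, and both new stereocentres are removed in the next step, so a diastereomer mixture is acceptable.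

Step 9
Reactants: 13 (6R,7S)-6-(TBS-oxy)-3-[1-hydroxy-2-(TBS-oxy)ethyl]-7-methyl-7-[(4R)-4-methyl-5-(TES-oxy)pentyl]oxepan-2-one
Product: 15 (3E,6R,7S)-6-(TBS-oxy)-3-[2-(TBS-oxy)ethylidene]-7-methyl-7-[(4R)-4-methyl-5-(TES-oxy)pentyl]oxepan-2-one, via mesylate 14 (not isolated)
Conditions: MeSO2Cl, Et3N, CH2Cl2, 0 °C; then DBU, 0 °C → rt
Reagents that add atoms: methanesulfonyl chloride, CS(=O)(=O)Cl (in 14 only)
Why: Mesylation and base-induced E1cB elimination through the lactone enolate. The E-alkylidene lactone, with C1 anti to the C20 carbonyl and syn to C4, is expected as the thermodynamically preferred isomer (as tiglate over angelate), and this is the geometry of the target.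

Step 10
Reactants: 15 (3E,6R,7S)-6-(TBS-oxy)-3-[2-(TBS-oxy)ethylidene]-7-methyl-7-[(4R)-4-methyl-5-(TES-oxy)pentyl]oxepan-2-one
Product: 17 (3E,6R,7S)-6-(TBS-oxy)-3-[2-(TBS-oxy)ethylidene]-7-methyl-7-[(4R)-4-methyl-5-(TES-oxy)pentyl]oxepan-2-yl acetate (C2 epimers), via aluminium lactolate 16 (not isolated)
Conditions: i-Bu2AlH, CH2Cl2, −78 °C; then pyridine, DMAP, Ac2O, −78 → 0 °C
Reagents that add atoms: diisobutylaluminium hydride, CC(C)C[AlH]CC(C)C (aluminium in 16 only); acetic anhydride, CC(=O)OC(C)=O
Why: Reductive acetylation of a lactone: 1,2-reduction of the conjugated lactone at low temperature gives a tetrahedral aluminium lactolate, which is acetylated in the flask before the seven-membered lactol can open. The acetal carbon forms as an inconsequential epimer mixture.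

Step 11
Reactants: 17 (3E,6R,7S)-6-(TBS-oxy)-3-[2-(TBS-oxy)ethylidene]-7-methyl-7-[(4R)-4-methyl-5-(TES-oxy)pentyl]oxepan-2-yl acetate
Product: 18 (2S,3R,6E)-3-(TBS-oxy)-6-[2-(TBS-oxy)ethylidene]-2-methyl-2-[(4R)-4-methyl-5-(TES-oxy)pentyl]oxepane
Conditions: Et3SiH, BF3·OEt2, CH2Cl2, −78 °C
Reagents that add atoms: none
Why: Ionic reduction: BF3 ionises the acetate to an oxocarbenium ion conjugated with the exocyclic alkene, and the silane delivers hydride to the oxygen-bearing carbon C20, as in Ferrier-type reductions of unsaturated lactol esters. C20 becomes CH2 and the C2=C3 geometry should be retained at low temperature.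

Step 12
Reactants: 18 (2S,3R,6E)-3-(TBS-oxy)-6-[2-(TBS-oxy)ethylidene]-2-methyl-2-[(4R)-4-methyl-5-(TES-oxy)pentyl]oxepane
Product: 19 (2R)-5-{(2S,3R,6E)-3-(TBS-oxy)-6-[2-(TBS-oxy)ethylidene]-2-methyloxepan-2-yl}-2-methylpentan-1-ol
Conditions: pyridinium 4-toluenesulfonate (cat.), MeOH/CH2Cl2, 0 °C
Reagents that add atoms: none
Why: Acid-catalysed methanolysis distinguishes the primary TES ether from the two bulkier TBS ethers.

Step 13
Reactants: 19 (2R)-5-{(2S,3R,6E)-3-(TBS-oxy)-6-[2-(TBS-oxy)ethylidene]-2-methyloxepan-2-yl}-2-methylpentan-1-ol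
Product: 20 (2R)-5-{(2S,3R,6E)-3-(TBS-oxy)-6-[2-(TBS-oxy)ethylidene]-2-methyloxepan-2-yl}-2-methylpentanal
Conditions: Dess–Martin periodinane, NaHCO3, CH2Cl2, 0 °C → rt
Reagents that add atoms: none
Why: Buffered Dess–Martin oxidation gives the alpha-methyl aldehyde under non-epimerising conditions; it is used at once.

Step 14
Reactants: 21 2-methylbut-3-yn-2-ol
Product: 23 (E)-4-iodo-2-methylbut-3-en-2-ol, via vinylstannane 22 (not isolated)
Conditions: Bu3SnH, PdCl2(PPh3)2 (cat.), THF, 0 °C → rt; then I2, CH2Cl2, 0 °C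
Reagents that add atoms: tributyltin hydride, CCCC[SnH](CCCC)CCCC (tin in 22 only); iodine, II
Why: Palladium-catalysed syn-hydrostannation places tin on the terminal carbon of the hindered propargylic alcohol, and iododestannylation proceeds with retention to give the E-iodide.

Step 15
Reactants: 20 (2R)-5-{(2S,3R,6E)-3-(TBS-oxy)-6-[2-(TBS-oxy)ethylidene]-2-methyloxepan-2-yl}-2-methylpentanal; 23 (E)-4-iodo-2-methylbut-3-en-2-ol
Product: 24 (3E,6R)-9-{(2S,3R,6E)-3-(TBS-oxy)-6-[2-(TBS-oxy)ethylidene]-2-methyloxepan-2-yl}-2,6-dimethylnon-3-ene-2,5-diol (C5 epimers)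
Conditions: CrCl2 (excess), NiCl2 (cat.), DMSO, rt
Reagents that add atoms: none
Why: Nozaki–Hiyama–Kishi reaction: the vinylchromium species adds to the aldehyde with retention of alkene geometry under non-basic conditions, so C11 is not epimerised. The free tertiary hydroxyl is tolerated, and the carbinol epimers converge in the next step.

Step 16
Reactants: 24 (3E,6R)-9-{(2S,3R,6E)-3-(TBS-oxy)-6-[2-(TBS-oxy)ethylidene]-2-methyloxepan-2-yl}-2,6-dimethylnon-3-ene-2,5-diol
Product: 25 (3E,6R)-9-{(2S,3R,6E)-3-(TBS-oxy)-6-[2-(TBS-oxy)ethylidene]-2-methyloxepan-2-yl}-2-hydroxy-2,6-dimethylnon-3-en-5-one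
Conditions: Dess–Martin periodinane, NaHCO3, CH2Cl2, 0 °C
Reagents that add atoms: none
Why: Oxidation of the secondary allylic alcohol to the enone; the tertiary alcohol cannot be oxidised, and the buffer protects C11.

Step 17
Reactants: 25 (3E,6R)-9-{(2S,3R,6E)-3-(TBS-oxy)-6-[2-(TBS-oxy)ethylidene]-2-methyloxepan-2-yl}-2-hydroxy-2,6-dimethylnon-3-en-5-one
Product: 26 (3E,6R)-2-hydroxy-9-[(2S,3R,6E)-3-hydroxy-6-(2-hydroxyethylidene)-2-methyloxepan-2-yl]-2,6-dimethylnon-3-en-5-one (CNP0270237.1)
Conditions: HF·pyridine, pyridine, THF, 0 °C → rt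
Reagents that add atoms: none
Why: Buffered fluoride cleavage of both TBS ethers avoids enolisation at C11. The tertiary allylic alcohol resists ionisation because the derived cation would be conjugated to the electron-poor enone.

## Compound list

1 | (R)-Wieland–Miescher ketone, (8aR)-8a-methyl-3,4,8,8a-tetrahydronaphthalene-1,6(2H,7H)-dione | C[C@@]12CCC(=O)C=C1CCCC2=O | starting material
2 | (4aR,5R)-5-hydroxy-4a-methyl-4,4a,5,6,7,8-hexahydronaphthalen-2(3H)-one | C[C@@]12CCC(=O)C=C1CCC[C@H]2O | intermediate
3 | (4aR,5R)-5-(TBS-oxy)-4a-methyl-4,4a,5,6,7,8-hexahydronaphthalen-2(3H)-one | C[C@@]12CCC(=O)C=C1CCC[C@H]2O[Si](C)(C)C(C)(C)C | intermediate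
4 | 3-[(1S,2R)-2-(TBS-oxy)-1-methyl-6-oxocyclohexyl]propanoic acid | C[C@@]1(CCC(=O)O)C(=O)CCC[C@H]1O[Si](C)(C)C(C)(C)C | intermediate
5 | 4,5,6,7-tetrachloro-1,3-dioxoisoindolin-2-yl 3-[(1S,2R)-2-(TBS-oxy)-1-methyl-6-oxocyclohexyl]propanoate | C[C@@]1(CCC(=O)ON2C(=O)c3c(Cl)c(Cl)c(Cl)c(Cl)c3C2=O)C(=O)CCC[C@H]1O[Si](C)(C)C(C)(C)C | intermediate
6 | (S)-3-bromo-2-methylpropan-1-ol | C[C@H](CBr)CO | starting material
7 | [(2S)-3-bromo-2-methylpropoxy]triethylsilane | C[C@H](CBr)CO[Si](CC)(CC)CC | intermediate
8 | [(2S)-2-methyl-3-(TES-oxy)propyl]magnesium bromide (formed in the flask) | C[C@H](C[Mg]Br)CO[Si](CC)(CC)CC | intermediate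
9 | bis[(2S)-2-methyl-3-(TES-oxy)propyl]zinc (formed in the flask) | C[C@H](C[Zn]C[C@@H](C)CO[Si](CC)(CC)CC)CO[Si](CC)(CC)CC | intermediate
10 | (2S,3R)-3-(TBS-oxy)-2-methyl-2-[(4R)-4-methyl-5-(TES-oxy)pentyl]cyclohexan-1-one | C[C@H](CCC[C@]1(C)C(=O)CCC[C@H]1O[Si](C)(C)C(C)(C)C)CO[Si](CC)(CC)CC | intermediate
11 | (6R,7S)-6-(TBS-oxy)-7-methyl-7-[(4R)-4-methyl-5-(TES-oxy)pentyl]oxepan-2-one | C[C@H](CCC[C@]1(C)OC(=O)CCC[C@H]1O[Si](C)(C)C(C)(C)C)CO[Si](CC)(CC)CC | intermediate
12 | 2-(TBS-oxy)acetaldehyde | O=CCO[Si](C)(C)C(C)(C)C | starting material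
13 | (6R,7S)-6-(TBS-oxy)-3-[1-hydroxy-2-(TBS-oxy)ethyl]-7-methyl-7-[(4R)-4-methyl-5-(TES-oxy)pentyl]oxepan-2-one (diastereomer mixture) | C[C@H](CCC[C@]1(C)OC(=O)C(C(O)CO[Si](C)(C)C(C)(C)C)CC[C@H]1O[Si](C)(C)C(C)(C)C)CO[Si](CC)(CC)CC | intermediate
14 | methanesulfonate of 13 (formed in the flask) | C[C@H](CCC[C@]1(C)OC(=O)C(C(OS(C)(=O)=O)CO[Si](C)(C)C(C)(C)C)CC[C@H]1O[Si](C)(C)C(C)(C)C)CO[Si](CC)(CC)CC | intermediate
15 | (3E,6R,7S)-6-(TBS-oxy)-3-[2-(TBS-oxy)ethylidene]-7-methyl-7-[(4R)-4-methyl-5-(TES-oxy)pentyl]oxepan-2-one | C[C@H](CCC[C@]1(C)OC(=O)/C(=C/CO[Si](C)(C)C(C)(C)C)CC[C@H]1O[Si](C)(C)C(C)(C)C)CO[Si](CC)(CC)CC | intermediate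
16 | diisobutylaluminium (3E,6R,7S)-6-(TBS-oxy)-3-[2-(TBS-oxy)ethylidene]-7-methyl-7-[(4R)-4-methyl-5-(TES-oxy)pentyl]oxepan-2-olate (formed in the flask) | C[C@H](CCC[C@]1(C)OC(O[Al](CC(C)C)CC(C)C)/C(=C/CO[Si](C)(C)C(C)(C)C)CC[C@H]1O[Si](C)(C)C(C)(C)C)CO[Si](CC)(CC)CC | intermediate
17 | (3E,6R,7S)-6-(TBS-oxy)-3-[2-(TBS-oxy)ethylidene]-7-methyl-7-[(4R)-4-methyl-5-(TES-oxy)pentyl]oxepan-2-yl acetate (C2 epimers) | C[C@H](CCC[C@]1(C)OC(OC(C)=O)/C(=C/CO[Si](C)(C)C(C)(C)C)CC[C@H]1O[Si](C)(C)C(C)(C)C)CO[Si](CC)(CC)CC | intermediate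
18 | (2S,3R,6E)-3-(TBS-oxy)-6-[2-(TBS-oxy)ethylidene]-2-methyl-2-[(4R)-4-methyl-5-(TES-oxy)pentyl]oxepane | C[C@H](CCC[C@]1(C)OC/C(=C/CO[Si](C)(C)C(C)(C)C)CC[C@H]1O[Si](C)(C)C(C)(C)C)CO[Si](CC)(CC)CC | intermediate
19 | (2R)-5-{(2S,3R,6E)-3-(TBS-oxy)-6-[2-(TBS-oxy)ethylidene]-2-methyloxepan-2-yl}-2-methylpentan-1-ol | C[C@H](CCC[C@]1(C)OC/C(=C/CO[Si](C)(C)C(C)(C)C)CC[C@H]1O[Si](C)(C)C(C)(C)C)CO | intermediate
20 | (2R)-5-{(2S,3R,6E)-3-(TBS-oxy)-6-[2-(TBS-oxy)ethylidene]-2-methyloxepan-2-yl}-2-methylpentanal | C[C@H](CCC[C@]1(C)OC/C(=C/CO[Si](C)(C)C(C)(C)C)CC[C@H]1O[Si](C)(C)C(C)(C)C)C=O | intermediate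
21 | 2-methylbut-3-yn-2-ol | CC(C)(O)C#C | starting material
22 | (E)-2-methyl-4-(tributylstannyl)but-3-en-2-ol (formed in the flask) | CCCC[Sn](CCCC)(CCCC)/C=C/C(C)(C)O | intermediate
23 | (E)-4-iodo-2-methylbut-3-en-2-ol | CC(C)(O)/C=C/I | intermediate
24 | (3E,6R)-9-{(2S,3R,6E)-3-(TBS-oxy)-6-[2-(TBS-oxy)ethylidene]-2-methyloxepan-2-yl}-2,6-dimethylnon-3-ene-2,5-diol (C5 epimers) | C[C@H](CCC[C@]1(C)OC/C(=C/CO[Si](C)(C)C(C)(C)C)CC[C@H]1O[Si](C)(C)C(C)(C)C)C(O)/C=C/C(C)(C)O | intermediate
25 | (3E,6R)-9-{(2S,3R,6E)-3-(TBS-oxy)-6-[2-(TBS-oxy)ethylidene]-2-methyloxepan-2-yl}-2-hydroxy-2,6-dimethylnon-3-en-5-one | C[C@H](CCC[C@]1(C)OC/C(=C/CO[Si](C)(C)C(C)(C)C)CC[C@H]1O[Si](C)(C)C(C)(C)C)C(=O)/C=C/C(C)(C)O | intermediate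
26 | (3E,6R)-2-hydroxy-9-[(2S,3R,6E)-3-hydroxy-6-(2-hydroxyethylidene)-2-methyloxepan-2-yl]-2,6-dimethylnon-3-en-5-one | C[C@H](CCC[C@]1(C)OC/C(=C/CO)CC[C@H]1O)C(=O)/C=C/C(C)(C)O | target

## Step count and risk

Total: 17 steps. Longest linear sequence: 15 steps (steps 1–4, 6–13, 15–17).

**Step 7 (key step).** The most likely failure is slow or incomplete oxygen transfer, because the carbonyl is flanked by a fully substituted carbon that also carries a beta-silyloxy group. That group's inductive pull lowers the migratory aptitude of C7, so some migration of the C3 methylene is conceivable. The fallback moves the insertion ahead of the fragment coupling and makes it enzymatic. It sets out from keto acid 4, a polar, water-compatible substrate. A Baeyer–Villiger monooxygenase of the cyclohexanone monooxygenase class (NADPH recycled by glucose dehydrogenase and glucose, aerated phosphate buffer) would give lactone acid F1. Esterification with N-hydroxytetrachlorophthalimide gives redox-active ester F2, and nickel-catalysed coupling with dialkylzinc 9 under the conditions of step 6 returns to the route at 11. F1 should be esterified promptly, because its free carboxyl group could in time accept the tertiary lactone oxygen.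

**Step 11 (with step 10).** Three processes threaten this step: hydride delivery to the conjugate position C2 of the alkoxyallyl cation (giving a ring enol ether), rotation about C2–C3 in the cation with loss of geometry, and Lewis-acid ionisation of the allylic C–O bonds of the product. The fallback forms the C20–O bond by substitution instead of reduction. It sets out from 15: excess i-Bu2AlH reduces the lactone fully to diol F3 (primary allylic alcohol at C20, tertiary alcohol at C7, alkene geometry unchanged). Corey–Kim chlorination (N-chlorosuccinimide, Me2S) converts only the primary allylic hydroxyl into allylic chloride F4. Williamson closure with NaH in THF at low temperature (7-exo-tet attack of the C7 alkoxide on C20) comes back to the route at 18. Low temperature is needed so that ring closure outruns silyl transfer from O6 to the neighbouring alkoxide.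

**Step 9.** The risks are erosion of E selectivity in the elimination and base-induced 1,4-elimination of silanolate from the product through its dienolate. The fallback replaces aldol/elimination by olefination and sets out from 11. The lithium enolate of 11 is phosphorylated with diethyl chlorophosphate to enol phosphate F5, which rearranges with a second equivalent of LiN(i-Pr)2 (1,3-phosphorus shift) to alpha-phosphono lactone F6. Horner–Wadsworth–Emmons reaction of F6 with aldehyde 12 (LiCl, DBU, MeCN) comes back at 15 without a beta-leaving-group intermediate.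

**Step 6.** The primary radical may be reduced or dimerised before nickel captures it, and the beta-branched dialkylzinc may transmetalate slowly. The fallback is a two-electron alkyl–alkyl Negishi coupling of an isolated iodide. It sets out from acid 4, which is converted by hypoiodite iododecarboxylation (PhI(OAc)2, I2, light) into iodide F7. Bromide 7 is converted by direct zinc insertion (Zn, I2 cat., N,N-dimethylacetamide) into alkylzinc bromide F8. Coupling of F7 and F8 with Pd2(dba)3, P(c-C5H9)3 and N-methylimidazole in THF/N-methylpyrrolidone comes back to the route at 10.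

## Further compounds

F1 | step 7 | 3-[(2S,3R)-3-(TBS-oxy)-2-methyl-7-oxooxepan-2-yl]propanoic acid | C[C@@]1(CCC(=O)O)OC(=O)CCC[C@H]1O[Si](C)(C)C(C)(C)C
F2 | step 7 | 4,5,6,7-tetrachloro-1,3-dioxoisoindolin-2-yl 3-[(2S,3R)-3-(TBS-oxy)-2-methyl-7-oxooxepan-2-yl]propanoate | C[C@@]1(CCC(=O)ON2C(=O)c3c(Cl)c(Cl)c(Cl)c(Cl)c3C2=O)OC(=O)CCC[C@H]1O[Si](C)(C)C(C)(C)C
F3 | step 11 | (5R,6S,10R)-5-(TBS-oxy)-2-[(E)-2-(TBS-oxy)ethylidene]-6,10-dimethyl-11-(TES-oxy)undecane-1,6-diol | C[C@H](CCC[C@](C)(O)[C@H](O[Si](C)(C)C(C)(C)C)CC/C(CO)=C\CO[Si](C)(C)C(C)(C)C)CO[Si](CC)(CC)CC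
F4 | step 11 | (5R,6S,10R)-5-(TBS-oxy)-2-[(E)-2-(TBS-oxy)ethylidene]-1-chloro-6,10-dimethyl-11-(TES-oxy)undecan-6-ol | C[C@H](CCC[C@](C)(O)[C@H](O[Si](C)(C)C(C)(C)C)CC/C(CCl)=C\CO[Si](C)(C)C(C)(C)C)CO[Si](CC)(CC)CC
F5 | step 9 | diethyl (6R,7S)-6-(TBS-oxy)-7-methyl-7-[(4R)-4-methyl-5-(TES-oxy)pentyl]-4,5,6,7-tetrahydrooxepin-2-yl phosphate | C[C@H](CCC[C@]1(C)OC(OP(=O)(OCC)OCC)=CCC[C@H]1O[Si](C)(C)C(C)(C)C)CO[Si](CC)(CC)CC
F6 | step 9 | diethyl {(6R,7S)-6-(TBS-oxy)-7-methyl-7-[(4R)-4-methyl-5-(TES-oxy)pentyl]-2-oxooxepan-3-yl}phosphonate (C3 epimers) | C[C@H](CCC[C@]1(C)OC(=O)C(P(=O)(OCC)OCC)CC[C@H]1O[Si](C)(C)C(C)(C)C)CO[Si](CC)(CC)CC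
F7 | step 6 | (2S,3R)-3-(TBS-oxy)-2-(2-iodoethyl)-2-methylcyclohexan-1-one | C[C@@]1(CCI)C(=O)CCC[C@H]1O[Si](C)(C)C(C)(C)C
F8 | step 6 | [(2S)-2-methyl-3-(TES-oxy)propyl]zinc bromide | C[C@H](C[Zn]Br)CO[Si](CC)(CC)CC
A1 | alternative 1 | (2E)-4-(TBS-oxy)-2-(2-{(2R,3R)-3-methyl-3-[(4R)-4-methyl-5-(TES-oxy)pentyl]oxiran-2-yl}ethyl)but-2-en-1-ol | C[C@H](CCC[C@@]1(C)O[C@@H]1CC/C(CO)=C\CO[Si](C)(C)C(C)(C)C)CO[Si](CC)(CC)CC
A2 | alternative 1 | (2S,3R,6E)-6-[2-(TBS-oxy)ethylidene]-2-methyl-2-[(4R)-4-methyl-5-(TES-oxy)pentyl]oxepan-3-ol | C[C@H](CCC[C@]1(C)OC/C(=C/CO[Si](C)(C)C(C)(C)C)CC[C@H]1O)CO[Si](CC)(CC)CC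
A3 | alternative 2 | 4-{[(3R,4S,8R)-3-(TBS-oxy)-4,8-dimethyl-9-(TES-oxy)non-1-en-4-yl]oxy}but-2-yn-1-ol | C[C@H](CCC[C@](C)(OCC#CCO)[C@H](O[Si](C)(C)C(C)(C)C)C=C)CO[Si](CC)(CC)CC
A4 | alternative 2 | (2Z)-2-iodo-4-(TBS-oxy)but-2-en-1-yl ether of (3R,4S,8R)-3-(TBS-oxy)-4,8-dimethyl-9-(TES-oxy)non-1-en-4-ol | C[C@H](CCC[C@](C)(OC/C(I)=C/CO[Si](C)(C)C(C)(C)C)[C@H](O[Si](C)(C)C(C)(C)C)C=C)CO[Si](CC)(CC)CC
A5 | alternative 3 | (2S,6R)-2-[(1R)-1-(TBS-oxy)pent-4-en-1-yl]-2,6-dimethylcyclohexan-1-one | C[C@@H]1CCC[C@@](C)([C@H](O[Si](C)(C)C(C)(C)C)CCC=C)C1=O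
A6 | alternative 3 | (3R,7S)-7-[(1R)-1-(TBS-oxy)pent-4-en-1-yl]-3,7-dimethyloxepan-2-one | C[C@@H]1CCC[C@@](C)([C@H](O[Si](C)(C)C(C)(C)C)CCC=C)OC1=O
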